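**Retrosynthetic overview**
- The strategy rests on ring A: C6 and C8 each carry an ArCH2–CH=C(CH3)2 chain that differs from an allyl group only in its terminal isopropylidene carbon. C6 and C8 are also the only free carbons of ring A, ortho/para to O5 and O7.
- The last step is methanolysis of four acetates. Before it, both trisubstituted side-chain alkenes are made at once by double cross-metathesis of 6,8-diallylkaempferol tetraacetate with 2-methyl-2-butene.
- The 6,8-diallyl pattern comes from a double aromatic Claisen rearrangement of a 5,7-bis(allyloxy)flavonol. The O-allyl groups are put on at the acetophenone stage.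
- Rings A and B are bought. Ring C (the pyranone) is the only ring formed, by Claisen–Schmidt condensation and Algar–Flynn–Oyamada oxidative cyclisation of the 2'-hydroxychalcone.
- The 4'-oxygen travels as a MOM ether and is changed to acetate at the allyl stage, so no acid meets the prenyl groups.

Key step: step 8

Remark: intermediates 6 and 8 are formed racemic and both stereocentres disappear when ring C aromatises. The SMILES of 8 shows one enantiomer of the trans racemate.

**Step 1**
Reactants: 1 2,4,6-trihydroxyacetophenone; 2 allyl bromide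
Product: 3 1-[2-hydroxy-4,6-bis(allyloxy)phenyl]ethanone
Conditions: allyl bromide (2.1 equiv), K2CO3 (2.2 equiv), acetone, reflux
Reagents that add atoms: allyl bromide (2), C=CCBr
Why: Williamson ether synthesis should stop at the diether because the remaining ortho hydroxyl is hydrogen-bonded to the acetyl C=O and is the least nucleophilic, while the aprotic carbonate medium favours O- over C-allylation.

**Step 2**
Reactants: 4 4-hydroxybenzaldehyde
Product: 5 4-(methoxymethoxy)benzaldehyde
Conditions: MOMCl (1.3 equiv), iPr2NEt, CH2Cl2, 0 °C to rt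
Reagents that add atoms: chloromethyl methyl ether, COCCl
Why: O-alkylation of the phenol gives an acetal that is stable to the hydroxide, peroxide and heat of steps 3 to 5, and masks the phenoxide that would otherwise deactivate the aldehyde and the later enone.

**Step 3**
Reactants: 3 1-[2-hydroxy-4,6-bis(allyloxy)phenyl]ethanone; 5 4-(methoxymethoxy)benzaldehyde
Product: 7 (E)-1-[2-hydroxy-4,6-bis(allyloxy)phenyl]-3-[4-(methoxymethoxy)phenyl]prop-2-en-1-one, via aldol adduct 6 (not isolated)
Conditions: KOH (50% aq.), EtOH, rt; then cold dilute HCl to pH 5–6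
Reagents that add atoms: none
Why: Claisen–Schmidt condensation of the methyl ketone enolate with the non-enolisable aldehyde, followed by E1cB loss of water, should give the conjugated E-chalcone; allyl and MOM ethers are inert to hydroxide.

**Step 4**
Reactants: 7 (E)-1-[2-hydroxy-4,6-bis(allyloxy)phenyl]-3-[4-(methoxymethoxy)phenyl]prop-2-en-1-one
Product: 9 5,7-bis(allyloxy)-3-hydroxy-2-[4-(methoxymethoxy)phenyl]-4H-chromen-4-one, via trans-dihydroflavonol 8 (not isolated)
Conditions: 30% aq. H2O2, aq. NaOH, MeOH/THF, 0 °C to rt; then cold dilute HCl to pH 5–6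
Reagents that add atoms: hydrogen peroxide, OO
Why: Algar–Flynn–Oyamada oxidation: the phenoxide closes 6-endo onto C-β with oxygen transfer from hydroperoxide to C-α, and the dihydroflavonol is oxidised further to the flavonol; low temperature should disfavour the aurone-forming closure, and the isolated allyl alkenes do not react with the nucleophilic oxidant.

**Step 5**
Reactants: 9 5,7-bis(allyloxy)-3-hydroxy-2-[4-(methoxymethoxy)phenyl]-4H-chromen-4-one
Product: 11 6,8-diallyl-3,5,7-trihydroxy-2-[4-(methoxymethoxy)phenyl]-4H-chromen-4-one, via 8-allyl-7-hydroxy mono-Claisen intermediate 10 (not isolated)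
Conditions: N,N-diethylaniline, 200–210 °C (sealed tube or microwave), argon
Reagents that add atoms: none
Why: Two aromatic Claisen rearrangements ([3,3] shift, then tautomerisation, with an ortho shift/Cope relay to the para carbon if the ortho carbon is already taken) should converge on the 6,8-diallyl compound whichever ether moves first, because ring A has only C6 and C8 free; an unsubstituted allyl group cannot give normal/reverse isomers.

**Step 6**
Reactants: 11 6,8-diallyl-3,5,7-trihydroxy-2-[4-(methoxymethoxy)phenyl]-4H-chromen-4-one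
Product: 12 6,8-diallylkaempferol (6,8-diallyl-3,5,7-trihydroxy-2-(4-hydroxyphenyl)-4H-chromen-4-one)
Conditions: 3 M HCl, MeOH/THF, 50 °C
Reagents that add atoms: none
Why: Acid-catalysed acetal cleavage of the MOM ether is done here because the monosubstituted allyl alkenes resist acid-induced cyclisation onto the neighbouring phenols far better than prenyl groups would.

**Step 7**
Reactants: 12 6,8-diallylkaempferol
Product: 13 6,8-diallylkaempferol tetraacetate (6,8-diallyl-3,5,7-triacetoxy-2-(4-acetoxyphenyl)-4H-chromen-4-one)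
Conditions: Ac2O (excess), pyridine, DMAP (cat.), rt to 40 °C
Reagents that add atoms: acetic anhydride, CC(=O)OC(C)=O
Why: DMAP-catalysed acylation should esterify all four hydroxyls, including the chelated and flanked 5-OH, as kaempferol itself is peracetylated under these conditions.

**Step 8**
Reactants: 13 6,8-diallylkaempferol tetraacetate; 14 2-methyl-2-butene
Product: 15 6,8-diprenylkaempferol tetraacetate (3,5,7-triacetoxy-2-(4-acetoxyphenyl)-6,8-bis(3-methylbut-2-enyl)-4H-chromen-4-one)
Conditions: second-generation Grubbs catalyst (H2IMes)(PCy3)Cl2Ru=CHPh (5 mol% per allyl group, in two portions), 2-methyl-2-butene/CH2Cl2 1:1 (large excess of alkene), sealed tube, 40 °C, argon; 1,4-benzoquinone (10 mol%) optional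
Reagents that add atoms: 2-methyl-2-butene (14), CC=C(C)C
Why: Olefin cross-metathesis by the Chauvin mechanism: after loss of PCy3 the ruthenium benzylidene is turned by 2-methyl-2-butene into isopropylidene and ethylidene carbenes, which add [2+2] to a terminal allyl C=C of 13 to give a ruthenacyclobutane that cycloreverts to ArCH2–CH=C(CH3)2 and Ru=CH2, the latter re-entering the cycle with 2-methyl-2-butene and releasing propene. The closest known reaction type is the cross-metathesis of allylarenes, including acetylated ortho-allylphenols, with 2-methyl-2-butene to give prenylarenes. No ring is closed (ring closure between the meta-placed C6 and C8 chains is geometrically impossible) and no stereocentre is formed; each new alkene carries two identical methyl groups, so there is no E/Z issue. The step needs cross- over self-metathesis, full conversion of both chains and no allyl-to-propenyl migration: the solvent-level excess of 2-methyl-2-butene should secure the first two and carry any crotyl chain from ethylidene transfer on to prenyl, while the trisubstituted product alkenes are too hindered to re-enter. Acetylation of all four hydroxyls removes the 3-OH/4-C=O/5-OH chelating array and the acidic phenols that could bind ruthenium and promote hydride-mediated isomerisation.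

**Step 9**
Reactants: 15 6,8-diprenylkaempferol tetraacetate
Product: 16 6,8-diprenylkaempferol
Conditions: K2CO3 (5 equiv), degassed MeOH, 0 °C to rt, argon; then aq. NH4Cl/AcOH to pH 6
Reagents that add atoms: none
Why: Base-mediated transesterification of the four aryl acetates to methyl acetate should free the phenols under conditions that leave the acid-sensitive ortho-prenyl phenol units untouched; exclusion of air protects the 3-hydroxyflavone anion.

**Compound list**
1 | 2,4,6-trihydroxyacetophenone | CC(=O)c1c(O)cc(O)cc1O | starting material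
2 | allyl bromide | C=CCBr | starting material
3 | 1-[2-hydroxy-4,6-bis(allyloxy)phenyl]ethanone | CC(=O)c1c(O)cc(OCC=C)cc1OCC=C | intermediate
4 | 4-hydroxybenzaldehyde | O=Cc1ccc(O)cc1 | starting material
5 | 4-(methoxymethoxy)benzaldehyde | COCOc1ccc(C=O)cc1 | intermediate
6 | racemic aldol adduct, 1-[2-hydroxy-4,6-bis(allyloxy)phenyl]-3-hydroxy-3-[4-(methoxymethoxy)phenyl]propan-1-one | COCOc1ccc(C(O)CC(=O)c2c(O)cc(OCC=C)cc2OCC=C)cc1 | intermediate (not isolated)
7 | (E)-1-[2-hydroxy-4,6-bis(allyloxy)phenyl]-3-[4-(methoxymethoxy)phenyl]prop-2-en-1-one | COCOc1ccc(/C=C/C(=O)c2c(O)cc(OCC=C)cc2OCC=C)cc1 | intermediate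
8 | rac-(2R,3R)-trans-5,7-bis(allyloxy)-3-hydroxy-2-[4-(methoxymethoxy)phenyl]chroman-4-one | COCOc1ccc(cc1)[C@@H]1[C@@H](O)C(=O)c2c(OCC=C)cc(OCC=C)cc2O1 | intermediate (not isolated)
9 | 5,7-bis(allyloxy)-3-hydroxy-2-[4-(methoxymethoxy)phenyl]-4H-chromen-4-one | COCOc1ccc(cc1)-c1oc2cc(OCC=C)cc(OCC=C)c2c(=O)c1O | intermediate
10 | 8-allyl-5-(allyloxy)-3,7-dihydroxy-2-[4-(methoxymethoxy)phenyl]-4H-chromen-4-one | COCOc1ccc(cc1)-c1oc2c(CC=C)c(O)cc(OCC=C)c2c(=O)c1O | intermediate (not isolated)
11 | 6,8-diallyl-3,5,7-trihydroxy-2-[4-(methoxymethoxy)phenyl]-4H-chromen-4-one | COCOc1ccc(cc1)-c1oc2c(CC=C)c(O)c(CC=C)c(O)c2c(=O)c1O | intermediate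
12 | 6,8-diallylkaempferol | Oc1ccc(cc1)-c1oc2c(CC=C)c(O)c(CC=C)c(O)c2c(=O)c1O | intermediate
13 | 6,8-diallylkaempferol tetraacetate | CC(=O)Oc1ccc(cc1)-c1oc2c(CC=C)c(OC(C)=O)c(CC=C)c(OC(C)=O)c2c(=O)c1OC(C)=O | intermediate
14 | 2-methyl-2-butene | CC=C(C)C | starting material
15 | 6,8-diprenylkaempferol tetraacetate | CC(=O)Oc1ccc(cc1)-c1oc2c(CC=C(C)C)c(OC(C)=O)c(CC=C(C)C)c(OC(C)=O)c2c(=O)c1OC(C)=O | intermediate
16 | 6,8-diprenylkaempferol | CC(C)=CCc1c(O)c(CC=C(C)C)c2oc(-c3ccc(O)cc3)c(O)c(=O)c2c1O | target

**Totals**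
Total step count: 9. Longest linear sequence: 8 steps (steps 1, 3, 4, 5, 6, 7, 8, 9).

**Steps most likely to fail**

Step 4. With an alkoxy group at C6' the phenoxide may close 5-exo onto C-α instead of 6-endo onto C-β, which diverts material into a five-membered ring. The fallback separates oxidation from ring closure. It sets out from 7 and comes back at 12.
- The chelated 2'-OH is capped (MOMCl, NaH, DMF, 0 °C) to give (E)-1-[2,4-bis(allyloxy)-6-(methoxymethoxy)phenyl]-3-[4-(methoxymethoxy)phenyl]prop-2-en-1-one F1.
- Weitz–Scheffer epoxidation (H2O2, NaOH, MeOH/THF, 0 °C) should then give the racemic trans-epoxy ketone F2, with no free phenoxide present to cyclise during oxidation.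
- HCl/MeOH at 50 °C removes both MOM groups, and the freed phenol opens the epoxide at the benzylic carbon to give racemic trans-5,7-bis(allyloxy)-3-hydroxy-2-(4-hydroxyphenyl)chroman-4-one F3.
- Dehydrogenation with DDQ in 1,4-dioxane at 80 °C gives 5,7-bis(allyloxy)-3-hydroxy-2-(4-hydroxyphenyl)-4H-chromen-4-one F4.
- Heating F4 as in step 5 gives 12 directly.

Step 8. The exchange may stall after one chain, ethylidene may be transferred in place of isopropylidene, or the double bond may migrate into conjugation with ring A before metathesis. The fallback builds the isopropylidene by carbonyl olefination. It sets out from 12 and comes back at 16.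
- MOMCl, NaH, DMF gives 6,8-diallyl-3,5,7-tris(methoxymethoxy)-2-[4-(methoxymethoxy)phenyl]-4H-chromen-4-one F9.
- Lemieux–Johnson cleavage (OsO4 cat., NaIO4, 2,6-lutidine, dioxane/H2O) gives the 6,8-bis(2-oxoethyl) dialdehyde F10.
- Wittig olefination with isopropylidenetriphenylphosphorane (isopropyltriphenylphosphonium iodide, n-BuLi, THF, −78 to 0 °C) gives 6,8-diprenylkaempferol tetrakis(methoxymethyl) ether F11.
- Brief treatment with HCl in MeOH at rt then frees 16.

Step 5. The second sigmatropic shift may not go to completion, a freed phenol may add to its neighbouring allyl alkene, or the MOM ether may be lost at 200 °C. The fallback moves the rearrangement to the simple acetophenone, before ring C exists. It sets out from 3 and comes back at 12.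
- Heating 3 in N,N-diethylaniline at 200 °C gives 1-(3,5-diallyl-2,4,6-trihydroxyphenyl)ethanone F5.
- MOMCl, iPr2NEt, CH2Cl2 gives 1-[3,5-diallyl-2-hydroxy-4,6-bis(methoxymethoxy)phenyl]ethanone F6.
- Claisen–Schmidt condensation with 5 (KOH, EtOH) gives the 3',5'-diallyl chalcone F7.
- Algar–Flynn–Oyamada oxidation (H2O2, NaOH, MeOH) gives 6,8-diallyl-3-hydroxy-5,7-bis(methoxymethoxy)-2-[4-(methoxymethoxy)phenyl]-4H-chromen-4-one F8.
- HCl/MeOH at 50 °C removes the three MOM groups to give 12.

**Further compounds**
F1 | step 4 | (E)-1-[2,4-bis(allyloxy)-6-(methoxymethoxy)phenyl]-3-[4-(methoxymethoxy)phenyl]prop-2-en-1-one | COCOc1ccc(/C=C/C(=O)c2c(OCOC)cc(OCC=C)cc2OCC=C)cc1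
F2 | step 4 | racemic trans-[2,4-bis(allyloxy)-6-(methoxymethoxy)phenyl]{3-[4-(methoxymethoxy)phenyl]oxiran-2-yl}methanone | COCOc1ccc(cc1)[C@H]1O[C@@H]1C(=O)c1c(OCOC)cc(OCC=C)cc1OCC=C
F3 | step 4 | racemic trans-5,7-bis(allyloxy)-3-hydroxy-2-(4-hydroxyphenyl)chroman-4-one | Oc1ccc(cc1)[C@@H]1[C@@H](O)C(=O)c2c(OCC=C)cc(OCC=C)cc2O1
F4 | step 4 | 5,7-bis(allyloxy)-3-hydroxy-2-(4-hydroxyphenyl)-4H-chromen-4-one | Oc1ccc(cc1)-c1oc2cc(OCC=C)cc(OCC=C)c2c(=O)c1O
F5 | step 5 | 1-(3,5-diallyl-2,4,6-trihydroxyphenyl)ethanone | CC(=O)c1c(O)c(CC=C)c(O)c(CC=C)c1O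
F6 | step 5 | 1-[3,5-diallyl-2-hydroxy-4,6-bis(methoxymethoxy)phenyl]ethanone | CC(=O)c1c(O)c(CC=C)c(OCOC)c(CC=C)c1OCOC
F7 | step 5 | (E)-1-[3,5-diallyl-2-hydroxy-4,6-bis(methoxymethoxy)phenyl]-3-[4-(methoxymethoxy)phenyl]prop-2-en-1-one | COCOc1ccc(/C=C/C(=O)c2c(O)c(CC=C)c(OCOC)c(CC=C)c2OCOC)cc1
F8 | step 5 | 6,8-diallyl-3-hydroxy-5,7-bis(methoxymethoxy)-2-[4-(methoxymethoxy)phenyl]-4H-chromen-4-one | COCOc1ccc(cc1)-c1oc2c(CC=C)c(OCOC)c(CC=C)c(OCOC)c2c(=O)c1O
F9 | step 8 | 6,8-diallyl-3,5,7-tris(methoxymethoxy)-2-[4-(methoxymethoxy)phenyl]-4H-chromen-4-one | COCOc1ccc(cc1)-c1oc2c(CC=C)c(OCOC)c(CC=C)c(OCOC)c2c(=O)c1OCOC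
F10 | step 8 | 3,5,7-tris(methoxymethoxy)-2-[4-(methoxymethoxy)phenyl]-6,8-bis(2-oxoethyl)-4H-chromen-4-one | COCOc1ccc(cc1)-c1oc2c(CC=O)c(OCOC)c(CC=O)c(OCOC)c2c(=O)c1OCOC
F11 | step 8 | 3,5,7-tris(methoxymethoxy)-2-[4-(methoxymethoxy)phenyl]-6,8-bis(3-methylbut-2-enyl)-4H-chromen-4-one | COCOc1ccc(cc1)-c1oc2c(CC=C(C)C)c(OCOC)c(CC=C(C)C)c(OCOC)c2c(=O)c1OCOC
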